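**Retrosynthetic overview**

1. The strategy rests on the C2–C3 bond of pyranone ring C. C2 carries O1 and aryl ring B, and C3 carries the hydroxyl and sits α to the C4 ketone, so the same atoms exist as O1–C2(aryl)–O3–C3H2–C4(=O) in a benzylidene acetal of a 2,ω-dihydroxyacetophenone.
2. Key disconnection C2–C3: racemic seven-membered 1,3-benzodioxepin-5-one 12 contracts to ring C under a chiral Brønsted acid by an O3-to-C3 shift, setting C2 and C3 together.
3. Acetal 12 comes from ketol 8 and aldehyde acetal 11 (two C2–O bonds); ketol 8 comes from methyl ketone 5 by Rubottom oxidation.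
4. Ring A is taken from 2',6'-dihydroxy-4'-methoxyacetophenone; O-allylation, silylation of the other hydroxyl and Claisen rearrangement fix which oxygen becomes O1 and place the C8 side chain.
5. Ring order: rings A and B are bought, the seven-membered acetal ring is made and then contracted to ring C; the side chain stays allyl through the cationic step (a prenyl alkene ortho to O1 would trap the cation) and is turned into prenyl by cross-metathesis before desilylation.

Key step: step 8

Remark: the sense of induction of the chiral acid cannot be derived with certainty, so whichever catalyst enantiomer favours the drawn configuration is used.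

**Route**

Step 1
Reactants: 1 1-(2,6-dihydroxy-4-methoxyphenyl)ethanone; 2 allyl bromide
Product: 3 1-[2-(allyloxy)-6-hydroxy-4-methoxyphenyl]ethanone
Conditions: allyl bromide (1.05 equiv), K2CO3 (1.1 equiv), acetone, reflux
Reagents that add atoms: none
Why: Williamson etherification; the two hydroxyls of 1 are equivalent, and after the first alkylation the remaining one is locked in a hydrogen bond to the ketone and should resist a second alkylation.

Step 2
Reactants: 3 1-[2-(allyloxy)-6-hydroxy-4-methoxyphenyl]ethanone
Product: 4 1-[2-(allyloxy)-6-(tert-butyldimethylsilyloxy)-4-methoxyphenyl]ethanone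
Conditions: TBSCl (1.3 equiv), imidazole (2.5 equiv), DMAP (cat.), DMF, rt to 40 °C
Reagents that add atoms: tert-butyldimethylsilyl chloride, CC(C)(C)[Si](C)(C)Cl
Why: Silylation of the only free phenol, so the two ring A oxygens are told apart without relying on steric selectivity: the silylated one becomes the C5 oxygen and the allylated one becomes O1.

Step 3
Reactants: 4 1-[2-(allyloxy)-6-(tert-butyldimethylsilyloxy)-4-methoxyphenyl]ethanone
Product: 5 1-[3-allyl-6-(tert-butyldimethylsilyloxy)-2-hydroxy-4-methoxyphenyl]ethanone
Conditions: N,N-diethylaniline, 190 °C, sealed tube, argon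
Reagents that add atoms: none
Why: Aromatic Claisen rearrangement; the only open ortho position of the allyl ether is C3 (the other carries the acetyl group), so the allyl group lands next to the phenol it frees.

Step 4
Reactants: 5 1-[3-allyl-6-(tert-butyldimethylsilyloxy)-2-hydroxy-4-methoxyphenyl]ethanone
Product: 8 1-[3-allyl-6-(tert-butyldimethylsilyloxy)-2-hydroxy-4-methoxyphenyl]-2-hydroxyethanone, via bis(trimethylsilyl) enol ether 6 (not isolated), via bis(trimethylsilyl) ketol ether 7 (not isolated)
Conditions: TMSOTf (2.4 equiv), Et3N (3.5 equiv), CH2Cl2, 0 °C; then mCPBA (1.05 equiv), NaHCO3, CH2Cl2, −20 °C; then citric acid, MeOH, 0 °C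
Reagents that add atoms: 3-chloroperbenzoic acid, O=C(OO)c1cccc(Cl)c1; trimethylsilyl triflate, C[Si](C)(C)OS(=O)(=O)C(F)(F)F (its silicon stays only in 6 and 7)
Why: Rubottom oxidation; soft enolisation silylates both the phenol and the methyl ketone, the electron-rich enol silane should be epoxidised much faster than the monosubstituted allyl alkene, and mild acid methanolysis removes both trimethylsilyl groups while the aryl tert-butyldimethylsilyl ether stays.

Step 5
Reactants: 9 4-hydroxybenzaldehyde
Product: 10 4-(tert-butyldimethylsilyloxy)benzaldehyde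
Conditions: TBSCl (1.1 equiv), imidazole (2 equiv), CH2Cl2, rt
Reagents that add atoms: tert-butyldimethylsilyl chloride, CC(C)(C)[Si](C)(C)Cl
Why: Standard phenol silylation; the silyl ether prevents quinone methide formation in the later cation and keeps the para oxygen as a donor.

Step 6
Reactants: 10 4-(tert-butyldimethylsilyloxy)benzaldehyde
Product: 11 tert-butyl[4-(dimethoxymethyl)phenoxy]dimethylsilane
Conditions: HC(OMe)3 (3 equiv), PPTS (cat.), MeOH, rt; Et3N quench
Reagents that add atoms: trimethyl orthoformate, COC(OC)OC
Why: Acid-catalysed acetalisation driven by the orthoformate as water scavenger; the aryl silyl ether should tolerate the weak acid.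

Step 7
Reactants: 8 1-[3-allyl-6-(tert-butyldimethylsilyloxy)-2-hydroxy-4-methoxyphenyl]-2-hydroxyethanone; 11 tert-butyl[4-(dimethoxymethyl)phenoxy]dimethylsilane
Product: 12 rac-9-allyl-6-(tert-butyldimethylsilyloxy)-2-[4-(tert-butyldimethylsilyloxy)phenyl]-8-methoxy-4H-1,3-benzodioxepin-5-one
Conditions: PPTS (10 mol%), toluene, 60 °C, 200 mbar (MeOH distilled off); Et3N quench; chromatography on Et3N-deactivated silica
Reagents that add atoms: none
Why: Transacetalisation; the primary hydroxyl exchanges first, the phenol then closes the seven-membered ring on the oxocarbenium ion as methanol is removed, and the pyridinium acid is too weak to enolise the ketone, so the acetal should be isolable before any rearrangement.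

Step 8
Reactants: 12 rac-9-allyl-6-(tert-butyldimethylsilyloxy)-2-[4-(tert-butyldimethylsilyloxy)phenyl]-8-methoxy-4H-1,3-benzodioxepin-5-one
Product: 14 (2R,3R)-8-allyl-5-(tert-butyldimethylsilyloxy)-2-[4-(tert-butyldimethylsilyloxy)phenyl]-3-hydroxy-7-methoxychroman-4-one, via oxocarbenium–enediol ion pair 13 (not isolated)
Conditions: 3,3'-bis(2,4,6-triisopropylphenyl)-1,1'-binaphthyl-2,2'-diyl N-triflyl phosphoramide (10 mol%, enantiomer leading to the 2R,3R series), toluene (0.02 M), 5 Å MS, −20 °C to rt
Reagents that add atoms: none
Why: Proposed new method: the acid protonates the alkyl acetal oxygen (future O3) and cleaves its bond to the acetal carbon (future C2), giving a cation stabilised by O1 and the 4-silyloxyphenyl group and still tethered to the ketol, which the bifunctional catalyst anion tautomerises to the enediol (13); the enediol carbon C3 then attacks C2 and the C4 ketone is released directly, closing ring C by a 6-(enolendo)-endo-trig cyclisation, the O-to-C shift of a Petasis–Ferrier rearrangement, whose chiral-acid variants on cyclic vinyl acetals and hemiaminal vinyl ethers are the closest known reactions. Return of either oxygen to C2, including after the easier ionisation on the O1 side, only regenerates racemic 12, so both enantiomers of 12 drain through the same planar cation and the step is stereoconvergent. C2 is set by the face of the oxocarbenium ion left open in the contact ion pair with the chiral anion, with the aryl group pseudo-equatorial in the half-chair. C3 is set under thermodynamic control, because acid-mediated enolisation of the product ketol should equilibrate it to the 2,3-trans diequatorial isomer without touching C2. The step needs carbon attack through C3 and not C4, and no other nucleophile for the cation: C4 attack would be a 5-endo closure to a strained hydroxy aldehyde, the silyl ether on the C5 oxygen stops acetal return through the other phenol (which would lead to the 6-allyl isomer), the monosubstituted allyl alkene is too weak a π-nucleophile for a Prins closure, and high dilution with sieves limits intermolecular arylation and hydrolysis.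

Step 9
Reactants: 14 (2R,3R)-8-allyl-5-(tert-butyldimethylsilyloxy)-2-[4-(tert-butyldimethylsilyloxy)phenyl]-3-hydroxy-7-methoxychroman-4-one; 15 2-methyl-2-butene
Product: 16 (2R,3R)-5-(tert-butyldimethylsilyloxy)-2-[4-(tert-butyldimethylsilyloxy)phenyl]-3-hydroxy-7-methoxy-8-(3-methylbut-2-enyl)chroman-4-one
Conditions: 2-methyl-2-butene (excess), second-generation Grubbs catalyst (H2IMes)(PCy3)Cl2Ru=CHPh (5 mol%), 1,4-benzoquinone (10 mol%), CH2Cl2, 40 °C, sealed tube
Reagents that add atoms: none
Why: Olefin cross-metathesis of the terminal allyl alkene with 2-methyl-2-butene as isopropylidene donor (propene lost); the trisubstituted product should not re-enter the cycle, benzoquinone suppresses double-bond migration, and neither stereocentre is involved.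

Step 10
Reactants: 16 (2R,3R)-5-(tert-butyldimethylsilyloxy)-2-[4-(tert-butyldimethylsilyloxy)phenyl]-3-hydroxy-7-methoxy-8-(3-methylbut-2-enyl)chroman-4-one
Product: 17 (2R,3R)-3,5-dihydroxy-2-(4-hydroxyphenyl)-7-methoxy-8-(3-methylbut-2-enyl)chroman-4-one (CNP0265127.1)
Conditions: TBAF (2.4 equiv), AcOH (2.4 equiv), THF, 0 °C
Reagents that add atoms: none
Why: Fluoride cleavage of both aryl silyl ethers, driven by Si–F bond formation; the acetic acid buffer keeps phenoxide and enolate levels low, so C3 should not epimerise and the pyranone should not open at C2.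

**Compound list**

1 | 1-(2,6-dihydroxy-4-methoxyphenyl)ethanone (2',6'-dihydroxy-4'-methoxyacetophenone, commercial) | CC(=O)c1c(O)cc(OC)cc1O | starting material
2 | allyl bromide | C=CCBr | starting material
3 | 1-[2-(allyloxy)-6-hydroxy-4-methoxyphenyl]ethanone | CC(=O)c1c(O)cc(OC)cc1OCC=C | intermediate
4 | 1-[2-(allyloxy)-6-(tert-butyldimethylsilyloxy)-4-methoxyphenyl]ethanone | CC(=O)c1c(O[Si](C)(C)C(C)(C)C)cc(OC)cc1OCC=C | intermediate
5 | 1-[3-allyl-6-(tert-butyldimethylsilyloxy)-2-hydroxy-4-methoxyphenyl]ethanone | CC(=O)c1c(O[Si](C)(C)C(C)(C)C)cc(OC)c(CC=C)c1O | intermediate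
6 | bis(trimethylsilyl) enol ether of 5 (aryl trimethylsilyl ether and trimethylsilyl enol ether) | C=C(O[Si](C)(C)C)c1c(O[Si](C)(C)C(C)(C)C)cc(OC)c(CC=C)c1O[Si](C)(C)C | intermediate (not isolated)
7 | 1-[3-allyl-6-(tert-butyldimethylsilyloxy)-4-methoxy-2-(trimethylsilyloxy)phenyl]-2-(trimethylsilyloxy)ethanone | C[Si](C)(C)OCC(=O)c1c(O[Si](C)(C)C(C)(C)C)cc(OC)c(CC=C)c1O[Si](C)(C)C | intermediate (not isolated)
8 | 1-[3-allyl-6-(tert-butyldimethylsilyloxy)-2-hydroxy-4-methoxyphenyl]-2-hydroxyethanone | OCC(=O)c1c(O[Si](C)(C)C(C)(C)C)cc(OC)c(CC=C)c1O | intermediate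
9 | 4-hydroxybenzaldehyde | O=Cc1ccc(O)cc1 | starting material
10 | 4-(tert-butyldimethylsilyloxy)benzaldehyde | O=Cc1ccc(O[Si](C)(C)C(C)(C)C)cc1 | intermediate
11 | tert-butyl[4-(dimethoxymethyl)phenoxy]dimethylsilane | COC(OC)c1ccc(O[Si](C)(C)C(C)(C)C)cc1 | intermediate
12 | rac-9-allyl-6-(tert-butyldimethylsilyloxy)-2-[4-(tert-butyldimethylsilyloxy)phenyl]-8-methoxy-4H-1,3-benzodioxepin-5-one | COc1cc(O[Si](C)(C)C(C)(C)C)c2c(c1CC=C)OC(c1ccc(O[Si](C)(C)C(C)(C)C)cc1)OCC2=O | intermediate
13 | ring-opened oxocarbenium ion carrying the enediol, paired with the catalyst anion (cation shown) | C=CCc1c(OC)cc(O[Si](C)(C)C(C)(C)C)c(C(O)=CO)c1[O+]=Cc1ccc(O[Si](C)(C)C(C)(C)C)cc1 | intermediate (not isolated)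
14 | (2R,3R)-8-allyl-5-(tert-butyldimethylsilyloxy)-2-[4-(tert-butyldimethylsilyloxy)phenyl]-3-hydroxy-7-methoxychroman-4-one | COc1cc(O[Si](C)(C)C(C)(C)C)c2c(c1CC=C)O[C@H](c1ccc(O[Si](C)(C)C(C)(C)C)cc1)[C@@H](O)C2=O | intermediate
15 | 2-methyl-2-butene | CC=C(C)C | starting material
16 | (2R,3R)-5-(tert-butyldimethylsilyloxy)-2-[4-(tert-butyldimethylsilyloxy)phenyl]-3-hydroxy-7-methoxy-8-(3-methylbut-2-enyl)chroman-4-one | COc1cc(O[Si](C)(C)C(C)(C)C)c2c(c1CC=C(C)C)O[C@H](c1ccc(O[Si](C)(C)C(C)(C)C)cc1)[C@@H](O)C2=O | intermediate
17 | (2R,3R)-3,5-dihydroxy-2-(4-hydroxyphenyl)-7-methoxy-8-(3-methylbut-2-enyl)chroman-4-one | COc1cc(O)c2c(c1CC=C(C)C)O[C@H](c1ccc(O)cc1)[C@@H](O)C2=O | target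

**Step count**

Total steps: 10. Longest linear sequence: 8 (steps 1, 2, 3, 4, 7, 8, 9, 10).

**Steps most likely to fail**

Step 8. The ion pair may only return to the acetal, may be lost to hydrolysis or intermolecular arylation, or may close with poor facial selectivity or through an unselective background pathway. The fallback uses known chalcone epoxide chemistry, sets out from 5 and 10 and comes back at 14.
- The phenol of 5 is capped with MOMCl and iPr2NEt to give 1-[3-allyl-6-(tert-butyldimethylsilyloxy)-4-methoxy-2-(methoxymethoxy)phenyl]ethanone F1.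
- The lithium enolate of F1 (LiHMDS, THF, −78 °C) adds to 10 to give the racemic aldol 1-[3-allyl-6-(tert-butyldimethylsilyloxy)-4-methoxy-2-(methoxymethoxy)phenyl]-3-[4-(tert-butyldimethylsilyloxy)phenyl]-3-hydroxypropan-1-one F2.
- F2 is dehydrated with MsCl and Et3N to the (E)-chalcone F3.
- Catalytic asymmetric nucleophilic epoxidation of the enone with tert-butyl hydroperoxide and La(OiPr)3/BINOL/Ph3As=O, the ligand enantiomer chosen for this sense, should give the (αR,βS)-epoxy ketone F4.
- Dilute HCl in MeOH/THF cleaves the methoxymethyl ether, and the freed phenol opens the epoxide at the benzylic carbon with inversion (6-endo) to give 14.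

Step 7. The exchange equilibrium may lie against the chelated, hindered phenol oxygen, and the mixed aryl alkyl acetal may hydrolyse or rearrange without control during isolation. The fallback sets out from 8 and 10 and comes back at 12, and makes no compound outside the list (F0). Ketol 8 is silylated on both hydroxyls (TMSCl, Et3N) to the bis(trimethylsilyl) ether 7, which is condensed with aldehyde 10 itself under aprotic silyl-transfer acetalisation (TMSOTf cat., CH2Cl2, −78 °C, pyridine quench). This closes the acetal under kinetic control at low temperature and bypasses dimethyl acetal 11 and the protic acid.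

Step 4. The hindered chelated phenol and ketone may silylate incompletely, or the peracid may oxidise the electron-rich arene or the allyl group or over-oxidise the ketol. The fallback sets out from 5 and comes back at 8, and replaces the enol silane and peracid by direct enolate oxidation. KHMDS (2.2 equiv, THF, −78 °C) gives the dipotassium phenoxide–enolate of 5 F5, which is hydroxylated with 3-phenyl-2-(phenylsulfonyl)oxaziridine (Davis enolate oxidation, inert to alkenes at this temperature) and quenched with aqueous NH4Cl.

**Further compounds**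

F1 | step 8 | 1-[3-allyl-6-(tert-butyldimethylsilyloxy)-4-methoxy-2-(methoxymethoxy)phenyl]ethanone | COCOc1c(CC=C)c(OC)cc(O[Si](C)(C)C(C)(C)C)c1C(C)=O
F2 | step 8 | 1-[3-allyl-6-(tert-butyldimethylsilyloxy)-4-methoxy-2-(methoxymethoxy)phenyl]-3-[4-(tert-butyldimethylsilyloxy)phenyl]-3-hydroxypropan-1-one (racemic) | COCOc1c(CC=C)c(OC)cc(O[Si](C)(C)C(C)(C)C)c1C(=O)CC(O)c1ccc(O[Si](C)(C)C(C)(C)C)cc1
F3 | step 8 | (E)-1-[3-allyl-6-(tert-butyldimethylsilyloxy)-4-methoxy-2-(methoxymethoxy)phenyl]-3-[4-(tert-butyldimethylsilyloxy)phenyl]prop-2-en-1-one | COCOc1c(CC=C)c(OC)cc(O[Si](C)(C)C(C)(C)C)c1C(=O)/C=C/c1ccc(O[Si](C)(C)C(C)(C)C)cc1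
F4 | step 8 | [3-allyl-6-(tert-butyldimethylsilyloxy)-4-methoxy-2-(methoxymethoxy)phenyl] {(2R,3S)-3-[4-(tert-butyldimethylsilyloxy)phenyl]oxiran-2-yl} ketone | COCOc1c(CC=C)c(OC)cc(O[Si](C)(C)C(C)(C)C)c1C(=O)[C@@H]1O[C@H]1c1ccc(O[Si](C)(C)C(C)(C)C)cc1
F0 | step 7 | none | none
F5 | step 4 | dipotassium phenoxide–enolate of 5 | [K+].[K+].C=C([O-])c1c(O[Si](C)(C)C(C)(C)C)cc(OC)c(CC=C)c1[O-]
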